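**Strategy**

Everything rests on cutting the aryl ether bond O1–C8a of ring C. In ring A, C8a is ortho to C4a, which bears the C4 ketone, whereas the C5 and C7 oxygens are meta to it, so a fluorine placed on C8a is activated for addition–elimination. In the key step the C2 alkoxide of an enantiopure (S)-β-hydroxy ketone displaces this fluoride: the pyranone ring closes, the preset C2 stereocentre is not touched, and the prenyl group is locked at C8 rather than C6. The precursor joins a ring A aryllithium (fluorine between lithium and prenyl) to a ring B β-hydroxy Weinreb amide made by asymmetric transfer hydrogenation.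

Key step: step 9

Remark: flavanone numbering is used (ring A = benzo ring C4a–C8a, ring B = 2-aryl group, ring C = pyranone); the only stereocentre is C2 and its descriptor is S. Prenyl = 3-methylbut-2-en-1-yl, MOM = methoxymethyl.

**Route**

Step 1
Reactants: 1 methyl 4-hydroxybenzoate
Product: 3 methyl 4-hydroxy-3-(3-methylbut-2-en-1-yl)benzoate, via sodium phenoxide 2 (not isolated)
Conditions: NaH (1.0 equiv), toluene, rt; prenyl bromide (1.0 equiv), rt to 50 °C
Reagents that add atoms: prenyl bromide (1-bromo-3-methylbut-2-ene), CC(C)=CCBr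
Why: Phenoxide C-alkylation: the tight sodium phenoxide ion pair in a non-polar solvent should be alkylated by the allylic bromide at the ortho carbon rather than at oxygen, the para position being blocked by the ester, and tautomerisation restores the phenol.

Step 2
Reactants: 3 methyl 4-hydroxy-3-(3-methylbut-2-en-1-yl)benzoate
Product: 4 methyl 4-methoxy-3-(3-methylbut-2-en-1-yl)benzoate
Conditions: MeI (1.5 equiv), K2CO3 (2 equiv), acetone, reflux
Reagents that add atoms: iodomethane, CI
Why: Williamson ether synthesis on the phenoxide should give the aryl methyl ether that stays to the end as the ring B methoxy group.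

Step 3
Reactants: 4 methyl 4-methoxy-3-(3-methylbut-2-en-1-yl)benzoate
Product: 5 N-methoxy-3-[4-methoxy-3-(3-methylbut-2-en-1-yl)phenyl]-N-methyl-3-oxopropanamide
Conditions: LiN(i-Pr)2 (2.3 equiv), N-methoxy-N-methylacetamide (2.2 equiv), THF, −78 °C; then 4, −78 to −20 °C; cold 1 M HCl
Reagents that add atoms: N-methoxy-N-methylacetamide, CC(=O)N(C)OC
Why: Crossed Claisen condensation: the amide enolate should add to the non-enolisable benzoate and expel methoxide, the second equivalent of enolate holding the β-keto amide as its enolate until the quench.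

Step 4
Reactants: 5 N-methoxy-3-[4-methoxy-3-(3-methylbut-2-en-1-yl)phenyl]-N-methyl-3-oxopropanamide
Product: 6 (S)-3-hydroxy-N-methoxy-3-[4-methoxy-3-(3-methylbut-2-en-1-yl)phenyl]-N-methylpropanamide
Conditions: RuCl[(S,S)-TsDPEN](p-cymene) (1 mol %), HCO2H/Et3N (5:2), DMF, 30 °C
Reagents that add atoms: none
Why: Noyori asymmetric transfer hydrogenation: the hydride of the divalent ruthenium complex with the (S,S)-diamine ligand should reach the aryl ketone through the CH/π-organised six-membered transition state that turns aryl alkyl ketones into (S)-carbinols, which sets the later C2 centre, while the isolated alkenes and the amide are not reduced.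

Step 5
Reactants: 7 5-fluorobenzene-1,3-diol
Product: 8 1-fluoro-3,5-bis(methoxymethoxy)benzene
Conditions: MOMCl (2.5 equiv), i-Pr2NEt (3 equiv), CH2Cl2, 0 °C to rt
Reagents that add atoms: chloromethyl methyl ether (MOMCl), COCCl
Why: O-Alkylation of both phenols with the chloromethyl ether (acetal protection) should give ethers that survive the organolithium steps and are cleaved by mild acid at the end.

Step 6
Reactants: 8 1-fluoro-3,5-bis(methoxymethoxy)benzene
Product: 9 2,4-dibromo-3-fluoro-1,5-bis(methoxymethoxy)benzene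
Conditions: NBS (2.05 equiv), MeCN, 0 °C to rt, dark
Reagents that add atoms: N-bromosuccinimide, O=C1CCC(=O)N1Br
Why: Electrophilic aromatic bromination: each of the two equivalent positions next to fluorine is para to one acetal oxygen and ortho to the other and should be brominated in turn, the more hindered position between the two oxygens being left.

Step 7
Reactants: 9 2,4-dibromo-3-fluoro-1,5-bis(methoxymethoxy)benzene
Product: 12 2-bromo-3-fluoro-1,5-bis(methoxymethoxy)-4-(3-methylbut-2-en-1-yl)benzene, via aryllithium 10 (not isolated), via arylcopper 11 (not isolated)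
Conditions: n-BuLi (1.0 equiv), THF, −78 °C; CuBr·SMe2 (1.05 equiv), −78 °C; prenyl bromide (1.5 equiv), −78 to −20 °C
Reagents that add atoms: prenyl bromide (1-bromo-3-methylbut-2-ene), CC(C)=CCBr
Why: Bromine–lithium exchange of one of the two equivalent bromides, transmetalation to monovalent copper at −78 °C to stop loss of LiF, and SN2 coupling of the arylcopper at the unhindered primary terminus of the allylic bromide should give the linear prenyl arene.

Step 8
Reactants: 12 2-bromo-3-fluoro-1,5-bis(methoxymethoxy)-4-(3-methylbut-2-en-1-yl)benzene; 6 (S)-3-hydroxy-N-methoxy-3-[4-methoxy-3-(3-methylbut-2-en-1-yl)phenyl]-N-methylpropanamide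
Product: 16 (S)-1-[2-fluoro-4,6-bis(methoxymethoxy)-3-(3-methylbut-2-en-1-yl)phenyl]-3-hydroxy-3-[4-methoxy-3-(3-methylbut-2-en-1-yl)phenyl]propan-1-one, via chloromagnesium alkoxide 13 (not isolated), via aryllithium 14 (not isolated), via tetrahedral adduct 15 (not isolated)
Conditions: 12 (1.3 equiv), n-BuLi (1.25 equiv), THF, −78 °C; added to 6 pretreated with i-PrMgCl (1.0 equiv), THF, −78 °C; −78 to −40 °C; sat. aq NH4Cl
Reagents that add atoms: none
Why: Weinreb ketone synthesis: the aryllithium from bromine–lithium exchange should add to the amide whose hydroxyl is masked as the magnesium alkoxide, and the chelated tetrahedral adduct holds until the quench, so the ketone never meets the organometallic and the carbinol centre is not involved.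

Step 9
Reactants: 16 (S)-1-[2-fluoro-4,6-bis(methoxymethoxy)-3-(3-methylbut-2-en-1-yl)phenyl]-3-hydroxy-3-[4-methoxy-3-(3-methylbut-2-en-1-yl)phenyl]propan-1-one
Product: 18 (S)-5,7-bis(methoxymethoxy)-2-[4-methoxy-3-(3-methylbut-2-en-1-yl)phenyl]-8-(3-methylbut-2-en-1-yl)chroman-4-one, via potassium alkoxide 17 (not isolated)
Conditions: KN(SiMe3)2 (1.05 equiv), 18-crown-6 (1.1 equiv), THF, −78 to −20 °C; AcOH quench at −20 °C
Reagents that add atoms: none
Why: Deprotonation gives the C2 potassium alkoxide, which adds to C8a of ring A to form a Meisenheimer anion whose charge is taken up through C4a by the C4 carbonyl, and loss of fluoride restores the arene (intramolecular nucleophilic aromatic substitution by addition–elimination). The closest known reaction type is the base-mediated cyclisation of 1-(2-fluoroaryl)-3-hydroxyalkan-1-ones to chroman-4-ones. Ring C closes as a six-membered ring in the 6-exo-trig mode, the oxygen attacking the aromatic carbon whose C8a–C8 double bond lies outside the new ring. No stereocentre is formed: the C2 configuration was set by the catalyst in step 4, and since the C2–O bond is never broken it should be carried into the product with retention. The step needs ring closure to outrun retro-aldol cleavage and E1cB dehydration of the aldolate and to take place at C8a rather than at C5, which is secured by the ortho ketone, by the meta position of both acetal oxygens relative to C8a, by the six-membered transition state, by low temperature with one equivalent of base, and by fluoride being a far better leaving group in this mechanism than the C5 acetal oxygen.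

Step 10
Reactants: 18 (S)-5,7-bis(methoxymethoxy)-2-[4-methoxy-3-(3-methylbut-2-en-1-yl)phenyl]-8-(3-methylbut-2-en-1-yl)chroman-4-one
Product: 19 (S)-5,7-dihydroxy-2-[4-methoxy-3-(3-methylbut-2-en-1-yl)phenyl]-8-(3-methylbut-2-en-1-yl)chroman-4-one
Conditions: 3 M aq HCl, MeOH, 40 °C
Reagents that add atoms: none
Why: Acid-catalysed acetal cleavage (transacetalisation to methanol) should free the C5 and C7 phenols, the mild temperature being chosen to avoid cyclisation of the C8 prenyl group onto the C7 hydroxyl and to leave C2 untouched.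

**Compound list**

1 | methyl 4-hydroxybenzoate | COC(=O)c1ccc(O)cc1 | starting material
2 | sodium 4-(methoxycarbonyl)phenoxide | COC(=O)c1ccc([O-])cc1.[Na+] | intermediate
3 | methyl 4-hydroxy-3-(3-methylbut-2-en-1-yl)benzoate | COC(=O)c1ccc(O)c(CC=C(C)C)c1 | intermediate
4 | methyl 4-methoxy-3-(3-methylbut-2-en-1-yl)benzoate | COC(=O)c1ccc(OC)c(CC=C(C)C)c1 | intermediate
5 | N-methoxy-3-[4-methoxy-3-(3-methylbut-2-en-1-yl)phenyl]-N-methyl-3-oxopropanamide | COc1ccc(C(=O)CC(=O)N(C)OC)cc1CC=C(C)C | intermediate
6 | (S)-3-hydroxy-N-methoxy-3-[4-methoxy-3-(3-methylbut-2-en-1-yl)phenyl]-N-methylpropanamide | COc1ccc([C@@H](O)CC(=O)N(C)OC)cc1CC=C(C)C | intermediate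
7 | 5-fluorobenzene-1,3-diol (5-fluororesorcinol) | Oc1cc(O)cc(F)c1 | starting material
8 | 1-fluoro-3,5-bis(methoxymethoxy)benzene | COCOc1cc(F)cc(OCOC)c1 | intermediate
9 | 2,4-dibromo-3-fluoro-1,5-bis(methoxymethoxy)benzene | COCOc1cc(OCOC)c(Br)c(F)c1Br | intermediate
10 | [3-bromo-2-fluoro-4,6-bis(methoxymethoxy)phenyl]lithium | COCOc1cc(OCOC)c(Br)c(F)c1[Li] | intermediate
11 | [3-bromo-2-fluoro-4,6-bis(methoxymethoxy)phenyl]copper | COCOc1cc(OCOC)c(Br)c(F)c1[Cu] | intermediate
12 | 2-bromo-3-fluoro-1,5-bis(methoxymethoxy)-4-(3-methylbut-2-en-1-yl)benzene | COCOc1cc(OCOC)c(CC=C(C)C)c(F)c1Br | intermediate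
13 | chloromagnesium alkoxide of 6 | COc1ccc([C@@H](O[Mg]Cl)CC(=O)N(C)OC)cc1CC=C(C)C | intermediate
14 | [2-fluoro-4,6-bis(methoxymethoxy)-3-(3-methylbut-2-en-1-yl)phenyl]lithium | COCOc1cc(OCOC)c(CC=C(C)C)c(F)c1[Li] | intermediate
15 | tetrahedral lithium/magnesium adduct of 14 and 13 (hemiaminal centre undefined) | COc1ccc([C@@H](O[Mg]Cl)CC(O[Li])(N(C)OC)c2c(OCOC)cc(OCOC)c(CC=C(C)C)c2F)cc1CC=C(C)C | intermediate
16 | (S)-1-[2-fluoro-4,6-bis(methoxymethoxy)-3-(3-methylbut-2-en-1-yl)phenyl]-3-hydroxy-3-[4-methoxy-3-(3-methylbut-2-en-1-yl)phenyl]propan-1-one | COc1ccc([C@@H](O)CC(=O)c2c(OCOC)cc(OCOC)c(CC=C(C)C)c2F)cc1CC=C(C)C | intermediate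
17 | potassium alkoxide of 16 | COc1ccc([C@@H]([O-])CC(=O)c2c(OCOC)cc(OCOC)c(CC=C(C)C)c2F)cc1CC=C(C)C.[K+] | intermediate
18 | (S)-5,7-bis(methoxymethoxy)-2-[4-methoxy-3-(3-methylbut-2-en-1-yl)phenyl]-8-(3-methylbut-2-en-1-yl)chroman-4-one | COc1ccc([C@@H]2CC(=O)c3c(OCOC)cc(OCOC)c(CC=C(C)C)c3O2)cc1CC=C(C)C | intermediate
19 | (S)-5,7-dihydroxy-2-[4-methoxy-3-(3-methylbut-2-en-1-yl)phenyl]-8-(3-methylbut-2-en-1-yl)chroman-4-one | COc1ccc([C@@H]2CC(=O)c3c(O)cc(O)c(CC=C(C)C)c3O2)cc1CC=C(C)C | target

**Count and risks**

Total steps: 10. Longest linear sequence: 7 steps (steps 1, 2, 3, 4, 8, 9, 10); the ring A branch (steps 5, 6, 7) joins at step 8.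

Steps most likely to fail:

1. Step 9 (key step). Retro-aldol cleavage of the aldolate, which is reversible and would erode the enantiomeric purity, and E1cB loss of hydroxide to the chalcone may outrun the ring closure. Fallback, setting out from 16 and coming back at 18: the same O1–C8a bond would be closed at the 1,3-diketone level, where neither side reaction exists, and C2 would be set afterwards. Oxidation of 16 with Dess–Martin periodinane in CH2Cl2 should give 1-[2-fluoro-4,6-bis(methoxymethoxy)-3-prenylphenyl]-3-[4-methoxy-3-prenylphenyl]propane-1,3-dione F1. Warming F1 with K2CO3 in DMF should let the enolate oxygen displace the fluoride and give 5,7-bis(methoxymethoxy)-8-prenyl-2-[4-methoxy-3-prenylphenyl]-4H-chromen-4-one F2. Copper hydride conjugate reduction of F2 (Cu(OAc)2, DTBM-SEGPHOS, polymethylhydrosiloxane, t-BuOH, toluene) would then give 18; the ligand enantiomer that leads to the S product would have to be established on a small scale.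

2. Step 8. Loss of LiF from the ortho-fluoro aryllithium (aryne formation) and proton transfer from the amide α-position may outrun the addition to the hindered, chelated amide. Fallback, setting out from 6 and coming back at 16: acyl substitution would be replaced by addition to an aldehyde, which should be complete within minutes at −78 °C, followed by oxidation. Et3SiCl and imidazole in DMF should give (S)-N-methoxy-3-[4-methoxy-3-prenylphenyl]-N-methyl-3-(triethylsilyloxy)propanamide F3. Reduction with i-Bu2AlH in THF at −78 °C should give (S)-3-[4-methoxy-3-prenylphenyl]-3-(triethylsilyloxy)propanal F4. Addition of aryllithium 14 at −78 °C should give the carbinol (3S)-1-[2-fluoro-4,6-bis(methoxymethoxy)-3-prenylphenyl]-3-[4-methoxy-3-prenylphenyl]-3-(triethylsilyloxy)propan-1-ol F5 as a mixture of epimers at C1. Dess–Martin periodinane buffered with NaHCO3 should give the β-silyloxy ketone (S)-1-[2-fluoro-4,6-bis(methoxymethoxy)-3-prenylphenyl]-3-[4-methoxy-3-prenylphenyl]-3-(triethylsilyloxy)propan-1-one F6. HF·pyridine in THF/pyridine at 0 °C would remove the silyl group without base and give 16.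

3. Step 7. Attack of the arylcopper at the tertiary terminus of the allylic bromide (SN2' path, giving the 1,1-dimethylallyl isomer) and incomplete or double bromine–lithium exchange may spoil the coupling. Fallback, setting out from 9 and coming back at 12: the side chain would be built in two stages. Aryllithium 10 (n-BuLi, THF, −78 °C) would be trapped with allyl bromide (CuBr·SMe2, 10 mol %), whose two termini give the same product, to give 2-bromo-3-fluoro-1,5-bis(methoxymethoxy)-4-(prop-2-en-1-yl)benzene F7. Olefin cross-metathesis of F7 with 2-methylbut-2-ene as solvent (second-generation Grubbs catalyst, 40 °C) should turn the allyl into the prenyl group and give 12.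

**Further compounds**

F1 | step 9 | 1-[2-fluoro-4,6-bis(methoxymethoxy)-3-(3-methylbut-2-en-1-yl)phenyl]-3-[4-methoxy-3-(3-methylbut-2-en-1-yl)phenyl]propane-1,3-dione | COc1ccc(C(=O)CC(=O)c2c(OCOC)cc(OCOC)c(CC=C(C)C)c2F)cc1CC=C(C)C
F2 | step 9 | 5,7-bis(methoxymethoxy)-2-[4-methoxy-3-(3-methylbut-2-en-1-yl)phenyl]-8-(3-methylbut-2-en-1-yl)-4H-chromen-4-one | COc1ccc(-c2cc(=O)c3c(OCOC)cc(OCOC)c(CC=C(C)C)c3o2)cc1CC=C(C)C
F3 | step 8 | (S)-N-methoxy-3-[4-methoxy-3-(3-methylbut-2-en-1-yl)phenyl]-N-methyl-3-(triethylsilyloxy)propanamide | COc1ccc([C@@H](O[Si](CC)(CC)CC)CC(=O)N(C)OC)cc1CC=C(C)C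
F4 | step 8 | (S)-3-[4-methoxy-3-(3-methylbut-2-en-1-yl)phenyl]-3-(triethylsilyloxy)propanal | COc1ccc([C@@H](O[Si](CC)(CC)CC)CC=O)cc1CC=C(C)C
F5 | step 8 | (3S)-1-[2-fluoro-4,6-bis(methoxymethoxy)-3-(3-methylbut-2-en-1-yl)phenyl]-3-[4-methoxy-3-(3-methylbut-2-en-1-yl)phenyl]-3-(triethylsilyloxy)propan-1-ol (both C1 epimers) | COc1ccc([C@@H](O[Si](CC)(CC)CC)CC(O)c2c(OCOC)cc(OCOC)c(CC=C(C)C)c2F)cc1CC=C(C)C
F6 | step 8 | (S)-1-[2-fluoro-4,6-bis(methoxymethoxy)-3-(3-methylbut-2-en-1-yl)phenyl]-3-[4-methoxy-3-(3-methylbut-2-en-1-yl)phenyl]-3-(triethylsilyloxy)propan-1-one | COc1ccc([C@@H](O[Si](CC)(CC)CC)CC(=O)c2c(OCOC)cc(OCOC)c(CC=C(C)C)c2F)cc1CC=C(C)C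
F7 | step 7 | 2-bromo-3-fluoro-1,5-bis(methoxymethoxy)-4-(prop-2-en-1-yl)benzene | COCOc1cc(OCOC)c(CC=C)c(F)c1Br
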